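## The problem

Target 27 is a 5,7-dihydroxy-8-prenylisoflavone whose ring B is a 5-hydroxy-2,2-dimethyl-2H-chromen-8-yl unit: the pyran ring spans O2' and C3', and O4' is a free phenol. There is no stereocentre, so the difficulty lies in regiochemistry and functional-group tolerance.

- **Ring A.** It is a fully substituted phloroglucinol. O1 must close ring C, O5 and O7 must end as free phenols, and the prenyl group must sit on C8 between O7 and O1. Prenylation or Claisen chemistry on 5,7-dioxygenated acetophenones or chromones gives 6- and 8-isomers, and a 2,6-dihydroxyacetophenone can close ring C on either side.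
- **Ring B.** The pyran ring must use the oxygen ortho to the biaryl bond and the carbon between the two oxygens.
- **Sensitive groups.** A prenyl group next to a free phenol cyclises to a chroman under acid. Prenyl and chromene both rule out hydrogenolysis. The chromene is opened by strong Lewis acids. C2 of ring C is attacked by strong base. The last steps must therefore be mild.
- **Enabling feature.** C8 carries the carbon substituent, is flanked by the oxygenated carbons C7 and C8a, and lies para to O5. This is the pattern formed when a siloxyalkyne (its carbons become C8 and C7) combines with a 3-alkoxyvinylketene (carbonyl carbon becomes C8a, alkoxy carbon becomes C5). The three oxygens then arrive as hydroxyl, silyl ether and ethyl ether, and can be told apart.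

## Retrosynthesis

**27 from 26.** The two phenols O7 and O4' are released last from bis(triisopropylsilyl) ether 26 by fluoride. Silyl groups on both oxygens let one neutral operation finish the synthesis, and no acid or reductant meets the prenyl group or the chromene at the end.

**26 from 18 and 25.** The C3–C1' bond is cut by Suzuki coupling of 3-iodochromone 18 with chromenylboronate 25. Against a deoxybenzoin route, this keeps the synthesis convergent and lets each ring be finished on its own. The forward reaction must couple an ortho-alkoxy arylboronate with an iodochromone that carries a free, chelated 5-hydroxyl.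

**18 from 17.** The O5–ethyl bond is cleaved on iodochromone 17 with chelation to the C4 carbonyl. Doing this before the coupling keeps the boron Lewis acid away from the chromene of ring B. O7 is still silylated, so the prenyl group has no free neighbouring hydroxyl to cyclise onto.

**17 from 16 and 15.** Ring C is cut at O1–C2 and C2–C3: enaminone 16, made from hydroxyketone 15, closes with iodine to give 17. In 15 only one oxygen is free; O5 is ethylated and O7 silylated. Ring C can therefore form only on the side of the prenyl group, which makes C8 the prenylated carbon.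

**15 from 14, 12 and 11.** The C4a–C4 bond is cut by directed ortho-metalation. Phenol 11 is converted into methoxymethyl ether 12, which is lithiated between the methoxymethoxy and ethoxy groups and acetylated to 14; mild acid then frees O1 to give 15. Friedel–Crafts or Fries acylation would be acidic and would not distinguish the two open ring positions. The free hydroxyl of 11 is assigned as O1 because it can carry the directing group at once, and the silyl ether stays on as the O7 protecting group.

**11 from 6 and 5.** Ring A is cut into 3-ethoxycyclobut-2-en-1-one 6 and siloxyalkyne 5 through the bonds C8–C8a, C6–C7 and C4a–C8a. Prenylating a preformed phloroglucinol would require separate differentiation of three phenols. The annulation places the prenyl group and delivers the oxygens as OH, OSi and OEt in one step. The forward reaction needs regioselective [2+2] addition of the alkyne to the vinylketene.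

**5 from 2, 1 and 3.** The alkyne C–C bond is cut by Kowalski homologation: ester 2, made from acid 1, gives an ynolate that silyl chloride 3 traps on oxygen. The prenyl group of 5 is the acyl residue of 2, so no allylic alkylation is needed.

**25 from 23, 22, 20, 19, 21 and 3.** Boronate 25 comes from bromochromene 23 by bromine–lithium exchange. The pyran ring of 23 is cut at C4–C4a by Claisen rearrangement of propargyl ether 22, in which bromine blocks one ortho position. Ether 22 comes from phenol 20 and propargyl chloride 21, and 20 from 4-bromoresorcinol 19 by silylation of the unhindered hydroxyl with 3.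

## Roads not taken

**Alternative 1:** Chalcone epoxide rearrangement.
- **Cut and key step.** The cut runs through C3–C4 and O1–C2. BF3·OEt2 would open trans chalcone epoxide A2 at the benzylic carbon; the aroyl group shifts to that carbon, and the unveiled aldehyde is captured by the methoxymethyl-bearing oxygen to give tri-O-allyl isoflavone A1.
- **Merits.** The C3–aryl bond comes from aldol chemistry with no palladium, boron or iodine. The allyl ethers of A1 leave under neutral conditions with zerovalent palladium, which is gentler than step 9 of the chosen plan.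
- **Weak points.** BF3·OEt2 meets the prenyl group, the chromene and the acetal at once. The electron-rich ring B stabilises the benzylic cation strongly enough that fluorohydrin formation and hydride shift can compete with the aroyl shift. A2 also presupposes a ring A with prenyl between a methoxymethoxy and an allyloxy group, which leaves the differentiated 2-prenylphloroglucinol unsolved.
- **Comparison.** The end game is as short and milder. The chosen plan sets against this a constructive solution for ring A and a Lewis-acid step that occurs before the chromene is present.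

**Alternative 2:** Benzannulation of ring B.
- **Cut and key step.** Ring B is grown on a finished chromone. Irradiation of diazoketone A4 gives a dienylketene by Wolff rearrangement; with siloxyalkyne 5 this forms C2'–C3', C4'–C5' and C1'–C2' and gives phenol A3. Oxidative closure of the 2'-hydroxyl onto the 3'-prenyl group and deprotection would follow.
- **Merits.** O2' and O4' are differentiated automatically and no cross-coupling is needed. In this respect it is better than the chosen plan, which relies on a selective monosilylation of 19.
- **Weak points.** The annulation is spent on the easier ring. The 8-prenyl-5,7-dioxygenated chromone inside A4 is left to classical chemistry. The chromone is itself photoactive and electrophilic at C2, which puts the photochemical step and the diazo transfer at risk. The late oxidative chromene closure must also spare the second prenyl group.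
- **Comparison.** The chosen plan uses the same alkyne 5 on ring A, where the regiochemical gain is larger, and makes ring B in four conventional steps.

**Alternative 3:** Diels–Alder aromatisation.
- **Cut and key step.** Ring A is cut at C8–C8a and C5–C4a. The prenylated Chan-type diene A7 would add across the brominated C=C bond of 3-aryl-5-bromo-4-pyranone A6; loss of HBr, methanol and the silyl groups gives A5, one desilylation from the target.
- **Merits.** It is the shortest road, with no protecting-group work on ring A. It is better than the chosen plan in step count.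
- **Weak points.** A monocyclic 4-pyranone is a poor dienophile, and the reaction class is established for halochromones and haloquinones, not for A6. A diene with a substituent on its nucleophilic terminus reacts slowly. The acidic aromatisation would expose a fresh 7-hydroxyl next to the prenyl group and the chromene. A6 itself requires a statistical mono-arylation of a symmetric dihalopyranone.
- **Comparison.** The chosen plan sets against the shorter count a key step from a documented reaction class and standard reactions after it.

Key step: step 3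

Assumption: 3-ethoxycyclobut-2-en-1-one 6 is taken as purchasable. In ring A the free hydroxyl of the annulation product serves as O1 and the silyl ether as O7, which the symmetry of the 2-prenylresorcinol core permits.

## Steps

Step 1
Reactants: 1 4-methylpent-3-enoic acid
Product: 2 ethyl 4-methylpent-3-enoate
Conditions: EtI, K2CO3, DMF, rt
Reagents that add atoms: iodoethane, CCI
Why: Carboxylate O-alkylation (SN2) under weakly basic conditions avoids the lactonisation and double-bond migration that this β,γ-unsaturated acid risks under Fischer conditions.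

Step 2
Reactants: 2 ethyl 4-methylpent-3-enoate; 3 triisopropylsilyl chloride
Product: 5 triisopropyl[(5-methylhex-4-en-1-yn-1-yl)oxy]silane, via lithium ynolate 4 (not isolated)
Conditions: CH2Br2, LiTMP (lithium 2,2,6,6-tetramethylpiperidide), THF, −78 °C; 2; LiN(SiMe3)2 then n-BuLi, −78 °C → rt; 3, −78 °C → rt
Reagents that add atoms: dibromomethane, BrCBr
Why: Kowalski ester homologation: LiCHBr2 adds to the ester, enolisation and bromine–lithium exchange give a carbenoid whose prenyl group shifts to form lithium ynolate 4, and the bulky silyl chloride 3 traps it on oxygen, as is usual for triisopropylsilyl.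

Step 3
Reactants: 6 3-ethoxycyclobut-2-en-1-one; 5 triisopropyl[(5-methylhex-4-en-1-yn-1-yl)oxy]silane
Product: 11 5-ethoxy-2-(3-methylbut-2-en-1-yl)-3-(triisopropylsilyloxy)phenol, via ethoxyvinylketene 7 (not isolated), via vinylcyclobutenone 8 (not isolated), via dienylketene 9 (not isolated), via cyclohexadienone 10 (not isolated)
Conditions: toluene, 80 °C then 110 °C, sealed vessel, slight excess of 5
Reagents that add atoms: none
Why: Danheiser benzannulation; the closest known reaction type is the union of cyclobutenones with triisopropylsiloxyalkynes to give resorcinol monosilyl ethers. Heating opens 6 by 4π electrocyclic ring opening to ethoxyvinylketene 7. Alkyne 5 is polarised by its oxygen so that the prenyl-bearing carbon is nucleophilic; that carbon bonds to the ketene carbonyl carbon in a [2+2] cycloaddition and gives vinylcyclobutenone 8 as the one expected regioisomer. A second 4π opening gives dienylketene 9, reversibly, so the isomer with ketene and ethoxyvinyl groups cis is drained by ring closure. Ring A closes by thermal disrotatory 6π electrocyclisation, the ketene carbon bonding to the terminal methylene, to give dienone 10, which tautomerises to phenol 11. No stereocentre is formed, because the sp3 centre of 8 is lost on ring opening. The step needs the regiochemistry of the [2+2] addition and reaction at the ketene C=C bond only; the donor polarisation of the ynol ether and the electrophilic ketene carbon secure both. The vinylogous-ester character of 6 slows the first ring opening, which the higher final temperature is meant to overcome.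

Step 4
Reactants: 11 5-ethoxy-2-(3-methylbut-2-en-1-yl)-3-(triisopropylsilyloxy)phenol
Product: 12 [5-ethoxy-3-(methoxymethoxy)-2-(3-methylbut-2-en-1-yl)phenoxy]triisopropylsilane
Conditions: MOMCl, i-Pr2NEt, CH2Cl2, 0 °C → rt
Reagents that add atoms: chloromethyl methyl ether, COCCl
Why: O-alkylation of the only free phenol to its methoxymethyl acetal, chosen because it is a strong ortho-directing group for the next step and leaves again under mild acid.

Step 5
Reactants: 12 [5-ethoxy-3-(methoxymethoxy)-2-(3-methylbut-2-en-1-yl)phenoxy]triisopropylsilane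
Product: 14 1-[6-ethoxy-2-(methoxymethoxy)-3-(3-methylbut-2-en-1-yl)-4-(triisopropylsilyloxy)phenyl]ethan-1-one, via aryllithium 13 (not isolated)
Conditions: n-BuLi, TMEDA, THF, −20 → 0 °C; then MeC(O)N(OMe)Me, −78 → 0 °C
Reagents that add atoms: N-methoxy-N-methylacetamide, CC(=O)N(C)OC
Why: Directed ortho-metalation: the ring hydrogen between the methoxymethoxy and ethoxy groups is the only one flanked by two coordinating oxygens, the other lying beside the bulky non-coordinating silyl ether, and the Weinreb amide stops at the ketone.

Step 6
Reactants: 14 1-[6-ethoxy-2-(methoxymethoxy)-3-(3-methylbut-2-en-1-yl)-4-(triisopropylsilyloxy)phenyl]ethan-1-one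
Product: 15 1-[6-ethoxy-2-hydroxy-3-(3-methylbut-2-en-1-yl)-4-(triisopropylsilyloxy)phenyl]ethan-1-one
Conditions: HCl (cat.), MeOH–THF, rt
Reagents that add atoms: none
Why: Acid-catalysed transacetalisation removes the methoxymethyl group ortho to the carbonyl; the freed hydroxyl is held in a hydrogen bond to the ketone, which disfavours chroman formation with the prenyl group, and the aryl silyl ether is stable to dilute acid.

Step 7
Reactants: 15 1-[6-ethoxy-2-hydroxy-3-(3-methylbut-2-en-1-yl)-4-(triisopropylsilyloxy)phenyl]ethan-1-one
Product: 16 (2E)-3-(dimethylamino)-1-[6-ethoxy-2-hydroxy-3-(3-methylbut-2-en-1-yl)-4-(triisopropylsilyloxy)phenyl]prop-2-en-1-one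
Conditions: Me2NCH(OMe)2, toluene, 90 °C
Reagents that add atoms: N,N-dimethylformamide dimethyl acetal, COC(OC)N(C)C
Why: Condensation of the methyl ketone with the formamide acetal gives the enaminone, the standard one-carbon homologation for chromone synthesis; the chelated hydroxyl is not methylated.

Step 8
Reactants: 16 (2E)-3-(dimethylamino)-1-[6-ethoxy-2-hydroxy-3-(3-methylbut-2-en-1-yl)-4-(triisopropylsilyloxy)phenyl]prop-2-en-1-one
Product: 17 5-ethoxy-3-iodo-8-(3-methylbut-2-en-1-yl)-7-(triisopropylsilyloxy)-4H-chromen-4-one
Conditions: I2, pyridine, CHCl3, rt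
Reagents that add atoms: iodine, II
Why: Iodine-mediated cyclisation of a 2-hydroxyaryl enaminone (Gammill 3-iodochromone synthesis): α-iodination, attack of the phenol on the iminium carbon and loss of dimethylamine; only O1 is free, so ring C closes in one direction, and the prenyl alkene has no free ortho hydroxyl for iodoetherification.

Step 9
Reactants: 17 5-ethoxy-3-iodo-8-(3-methylbut-2-en-1-yl)-7-(triisopropylsilyloxy)-4H-chromen-4-one
Product: 18 5-hydroxy-3-iodo-8-(3-methylbut-2-en-1-yl)-7-(triisopropylsilyloxy)-4H-chromen-4-one
Conditions: BCl3, CH2Cl2, −78 → 0 °C; then ice-water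
Reagents that add atoms: none
Why: Chelation-assisted ether cleavage: BCl3 binds the C4 carbonyl and the peri oxygen, and chloride removes the ethyl group from that oxygen only; at this stage the chromene is absent and the prenyl group has a silylated neighbour.

Step 10
Reactants: 19 4-bromoresorcinol; 3 triisopropylsilyl chloride
Product: 20 2-bromo-5-(triisopropylsilyloxy)phenol
Conditions: 3 (1.0 equiv), imidazole, CH2Cl2, 0 °C
Reagents that add atoms: none
Why: Selective O-silylation: the hydroxyl ortho to bromine is shielded by the halogen and held in an O–H···Br contact, so the bulky silyl chloride should react at the remote hydroxyl, and one equivalent at low temperature limits bis-silylation.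

Step 11
Reactants: 20 2-bromo-5-(triisopropylsilyloxy)phenol; 21 3-chloro-3-methylbut-1-yne
Product: 22 {4-bromo-3-[(2-methylbut-3-yn-2-yl)oxy]phenoxy}triisopropylsilane
Conditions: DBU, CuCl2 (cat.), MeCN, 0 °C → rt
Reagents that add atoms: none
Why: Copper-catalysed O-propargylation of a phenol with a tertiary propargyl chloride (Godfrey conditions), which forms the hindered 1,1-dimethylpropargyl aryl ether at low temperature.

Step 12
Reactants: 22 {4-bromo-3-[(2-methylbut-3-yn-2-yl)oxy]phenoxy}triisopropylsilane
Product: 23 [(8-bromo-2,2-dimethyl-2H-chromen-5-yl)oxy]triisopropylsilane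
Conditions: PhNEt2, 150 °C
Reagents that add atoms: none
Why: Aryl propargyl ether Claisen rearrangement followed by 1,5-hydrogen shift and 6π oxa-electrocyclisation; bromine blocks one ortho position, so the [3,3] shift is productive only at the carbon between the two oxygens, which fixes the angular chromene.

Step 13
Reactants: 23 [(8-bromo-2,2-dimethyl-2H-chromen-5-yl)oxy]triisopropylsilane
Product: 25 {[2,2-dimethyl-8-(4,4,5,5-tetramethyl-1,3,2-dioxaborolan-2-yl)-2H-chromen-5-yl]oxy}triisopropylsilane, via chromenyllithium 24 (not isolated)
Conditions: n-BuLi, THF, −78 °C; then i-PrOBpin, −78 °C → rt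
Reagents that add atoms: 2-isopropoxy-4,4,5,5-tetramethyl-1,3,2-dioxaborolane, CC(C)OB1OC(C)(C)C(C)(C)O1
Why: Bromine–lithium exchange and borylation with the isopropoxy pinacol borate; the aryllithium is para to the silyl ether, so no silyl migration is possible, and the chromene alkene is inert at −78 °C.

Step 14
Reactants: 18 5-hydroxy-3-iodo-8-(3-methylbut-2-en-1-yl)-7-(triisopropylsilyloxy)-4H-chromen-4-one; 25 {[2,2-dimethyl-8-(4,4,5,5-tetramethyl-1,3,2-dioxaborolan-2-yl)-2H-chromen-5-yl]oxy}triisopropylsilane
Product: 26 3-[2,2-dimethyl-5-(triisopropylsilyloxy)-2H-chromen-8-yl]-5-hydroxy-8-(3-methylbut-2-en-1-yl)-7-(triisopropylsilyloxy)-4H-chromen-4-one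
Conditions: Pd(dppf)Cl2 (cat.), Na2CO3, 1,4-dioxane–H2O, 70 °C
Reagents that add atoms: none
Why: Suzuki–Miyaura coupling of a 3-iodochromone with an arylboronate, the standard isoflavone assembly; mild carbonate base and moderate temperature spare ring C, the chelated 5-hydroxyl does not interfere, and partial loss of a silyl group would be harmless because the next step removes both.

Step 15
Reactants: 26 3-[2,2-dimethyl-5-(triisopropylsilyloxy)-2H-chromen-8-yl]-5-hydroxy-8-(3-methylbut-2-en-1-yl)-7-(triisopropylsilyloxy)-4H-chromen-4-one
Product: 27 5,7-dihydroxy-3-(5-hydroxy-2,2-dimethyl-2H-chromen-8-yl)-8-(3-methylbut-2-en-1-yl)-4H-chromen-4-one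
Conditions: n-Bu4NF, AcOH, THF, 0 °C → rt
Reagents that add atoms: none
Why: Fluoride cleavage of both aryl silyl ethers under buffered conditions; nothing acidic, reducing or strongly basic touches the prenyl group, the chromene or ring C in the last step.

## Compound list

1 | 4-methylpent-3-enoic acid | CC(C)=CCC(=O)O | starting material
2 | ethyl 4-methylpent-3-enoate | CCOC(=O)CC=C(C)C | intermediate
3 | triisopropylsilyl chloride | CC(C)[Si](Cl)(C(C)C)C(C)C | starting material
4 | lithium 5-methylhex-4-en-1-yn-1-olate (not isolated) | [Li+].[O-]C#CCC=C(C)C | intermediate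
5 | triisopropyl[(5-methylhex-4-en-1-yn-1-yl)oxy]silane | CC(C)=CCC#CO[Si](C(C)C)(C(C)C)C(C)C | intermediate
6 | 3-ethoxycyclobut-2-en-1-one | CCOC1=CC(=O)C1 | starting material
7 | 3-ethoxybuta-1,3-dien-1-one (not isolated) | C=C(OCC)C=C=O | intermediate
8 | 4-(1-ethoxyethenyl)-2-(3-methylbut-2-en-1-yl)-3-(triisopropylsilyloxy)cyclobut-2-en-1-one, racemic (not isolated) | C=C(OCC)C1C(=O)C(CC=C(C)C)=C1O[Si](C(C)C)(C(C)C)C(C)C | intermediate
9 | (3E)-5-ethoxy-2-(3-methylbut-2-en-1-yl)-3-(triisopropylsilyloxy)hexa-1,3,5-trien-1-one, ketene and ethoxyvinyl groups cis (not isolated) | O=C=C(CC=C(C)C)/C(O[Si](C(C)C)(C(C)C)C(C)C)=C\C(OCC)=C | intermediate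
10 | 5-ethoxy-2-(3-methylbut-2-en-1-yl)-3-(triisopropylsilyloxy)cyclohexa-2,4-dien-1-one (not isolated) | CCOC1=CC(O[Si](C(C)C)(C(C)C)C(C)C)=C(CC=C(C)C)C(=O)C1 | intermediate
11 | 5-ethoxy-2-(3-methylbut-2-en-1-yl)-3-(triisopropylsilyloxy)phenol | CCOc1cc(O)c(CC=C(C)C)c(O[Si](C(C)C)(C(C)C)C(C)C)c1 | intermediate
12 | [5-ethoxy-3-(methoxymethoxy)-2-(3-methylbut-2-en-1-yl)phenoxy]triisopropylsilane | CCOc1cc(OCOC)c(CC=C(C)C)c(O[Si](C(C)C)(C(C)C)C(C)C)c1 | intermediate
13 | [6-ethoxy-2-(methoxymethoxy)-3-(3-methylbut-2-en-1-yl)-4-(triisopropylsilyloxy)phenyl]lithium (not isolated) | [Li]c1c(OCC)cc(O[Si](C(C)C)(C(C)C)C(C)C)c(CC=C(C)C)c1OCOC | intermediate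
14 | 1-[6-ethoxy-2-(methoxymethoxy)-3-(3-methylbut-2-en-1-yl)-4-(triisopropylsilyloxy)phenyl]ethan-1-one | CC(=O)c1c(OCC)cc(O[Si](C(C)C)(C(C)C)C(C)C)c(CC=C(C)C)c1OCOC | intermediate
15 | 1-[6-ethoxy-2-hydroxy-3-(3-methylbut-2-en-1-yl)-4-(triisopropylsilyloxy)phenyl]ethan-1-one | CC(=O)c1c(OCC)cc(O[Si](C(C)C)(C(C)C)C(C)C)c(CC=C(C)C)c1O | intermediate
16 | (2E)-3-(dimethylamino)-1-[6-ethoxy-2-hydroxy-3-(3-methylbut-2-en-1-yl)-4-(triisopropylsilyloxy)phenyl]prop-2-en-1-one | CN(C)/C=C/C(=O)c1c(OCC)cc(O[Si](C(C)C)(C(C)C)C(C)C)c(CC=C(C)C)c1O | intermediate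
17 | 5-ethoxy-3-iodo-8-(3-methylbut-2-en-1-yl)-7-(triisopropylsilyloxy)-4H-chromen-4-one | CCOc1cc(O[Si](C(C)C)(C(C)C)C(C)C)c(CC=C(C)C)c2occ(I)c(=O)c12 | intermediate
18 | 5-hydroxy-3-iodo-8-(3-methylbut-2-en-1-yl)-7-(triisopropylsilyloxy)-4H-chromen-4-one | CC(C)=CCc1c(O[Si](C(C)C)(C(C)C)C(C)C)cc(O)c2c(=O)c(I)coc12 | intermediate
19 | 4-bromoresorcinol | Oc1ccc(Br)c(O)c1 | starting material
20 | 2-bromo-5-(triisopropylsilyloxy)phenol | Oc1cc(O[Si](C(C)C)(C(C)C)C(C)C)ccc1Br | intermediate
21 | 3-chloro-3-methylbut-1-yne | C#CC(C)(C)Cl | starting material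
22 | {4-bromo-3-[(2-methylbut-3-yn-2-yl)oxy]phenoxy}triisopropylsilane | C#CC(C)(C)Oc1cc(O[Si](C(C)C)(C(C)C)C(C)C)ccc1Br | intermediate
23 | [(8-bromo-2,2-dimethyl-2H-chromen-5-yl)oxy]triisopropylsilane | CC1(C)C=Cc2c(O[Si](C(C)C)(C(C)C)C(C)C)ccc(Br)c2O1 | intermediate
24 | [2,2-dimethyl-5-(triisopropylsilyloxy)-2H-chromen-8-yl]lithium (not isolated) | [Li]c1ccc(O[Si](C(C)C)(C(C)C)C(C)C)c2C=CC(C)(C)Oc12 | intermediate
25 | {[2,2-dimethyl-8-(4,4,5,5-tetramethyl-1,3,2-dioxaborolan-2-yl)-2H-chromen-5-yl]oxy}triisopropylsilane | CC1(C)C=Cc2c(O[Si](C(C)C)(C(C)C)C(C)C)ccc(B3OC(C)(C)C(C)(C)O3)c2O1 | intermediate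
26 | 3-[2,2-dimethyl-5-(triisopropylsilyloxy)-2H-chromen-8-yl]-5-hydroxy-8-(3-methylbut-2-en-1-yl)-7-(triisopropylsilyloxy)-4H-chromen-4-one | CC(C)=CCc1c(O[Si](C(C)C)(C(C)C)C(C)C)cc(O)c2c(=O)c(-c3ccc(O[Si](C(C)C)(C(C)C)C(C)C)c4c3OC(C)(C)C=C4)coc12 | intermediate
27 | 5,7-dihydroxy-3-(5-hydroxy-2,2-dimethyl-2H-chromen-8-yl)-8-(3-methylbut-2-en-1-yl)-4H-chromen-4-one (CNP0246833.0) | CC(C)=CCc1c(O)cc(O)c2c(=O)c(-c3ccc(O)c4c3OC(C)(C)C=C4)coc12 | target

## Step count and risks

Total step count: 15. Longest linear sequence: 11 steps (steps 1–9, 14 and 15, from acid 1); the ring B branch (steps 10–13) joins at step 14.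

**Step 3 (key step).** The vinylogous-ester stabilisation of 6 may make the first ring opening slow. Dimerisation of the ethoxyvinylketene, or acylation of the product phenol by it, could then outrun the [2+2] addition to the alkyne. Fallback: build the same arene by directed metalation of a preformed ring. It sets out from silyl chloride 3 and a new starting material, benzene-1,3,5-triol F1, and comes back at phenol 11. F1 is monoetherified in ethanol with HCl to 5-ethoxybenzene-1,3-diol F2. This is protected with MOMCl and i-Pr2NEt as 1-ethoxy-3,5-bis(methoxymethoxy)benzene F3. F3 is lithiated with n-BuLi between the two acetal groups and alkylated, after transmetalation with CuBr·SMe2, with 1-bromo-3-methylbut-2-ene F4 to give 5-ethoxy-1,3-bis(methoxymethoxy)-2-(3-methylbut-2-en-1-yl)benzene F5. Methanolic HCl releases 5-ethoxy-2-(3-methylbut-2-en-1-yl)benzene-1,3-diol F6, and one equivalent of 3 with imidazole silylates one of its two equivalent hydroxyls to give 11.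

**Step 2.** The α-hydrogens of the β,γ-unsaturated ester are unusually acidic. Deprotonation by LiCHBr2, with migration of the double bond into conjugation, may compete with addition to the carbonyl group. Fallback: make the ynolate by oxidation of an acetylide. It sets out from silyl chloride 3 and 1-bromo-3-methylbut-2-ene F4, and comes back at ynolate 4 and thus at 5. F4 is coupled with (trimethylsilyl)ethynylmagnesium bromide under CuBr·SMe2 catalysis to trimethyl(5-methylhex-4-en-1-yn-1-yl)silane F7. K2CO3 in methanol gives 5-methylhex-4-en-1-yne F8. Its lithium acetylide (n-BuLi) is oxidised with t-BuOOLi to 4, which 3 traps as in the main route.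

**Step 5.** Lateral deprotonation of the doubly activated prenyl methylene, or enolisation of the Weinreb amide by the hindered aryllithium, would return 12 or give side-chain products. Fallback: use the free phenol itself as the directing element. It sets out from phenol 11 and comes back at hydroxyketone 15, bypassing steps 4–6. Magnesium-mediated ortho-formylation (MgCl2, Et3N, paraformaldehyde, MeCN, reflux) gives 6-ethoxy-2-hydroxy-3-(3-methylbut-2-en-1-yl)-4-(triisopropylsilyloxy)benzaldehyde F9; the only open ortho position is the required one. MeMgBr adds to give racemic 1-[6-ethoxy-2-hydroxy-3-(3-methylbut-2-en-1-yl)-4-(triisopropylsilyloxy)phenyl]ethan-1-ol F10, and MnO2 oxidises the benzylic alcohol to 15.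

**Step 9.** An ethyl ether is cleaved more slowly than a methyl ether. On longer exposure, hydrogen chloride may add to the prenyl alkene, or the silyl ether may be lost and the freed O7 may close onto the prenyl group. Fallback: move the cleavage behind the coupling and change its mechanism to iodide attack on a magnesium chelate. It sets out from iodochromone 17 and comes back at 26. Compound 17 is coupled with boronate 25 under the conditions of step 14 to give 3-[2,2-dimethyl-5-(triisopropylsilyloxy)-2H-chromen-8-yl]-5-ethoxy-8-(3-methylbut-2-en-1-yl)-7-(triisopropylsilyloxy)-4H-chromen-4-one F11. MgI2·OEt2 in toluene at 80 °C then removes the peri ethyl group in a medium free of protic acid, giving 26.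

## Further compounds

F1 | step 3 | benzene-1,3,5-triol | Oc1cc(O)cc(O)c1
F2 | step 3 | 5-ethoxybenzene-1,3-diol | CCOc1cc(O)cc(O)c1
F3 | step 3 | 1-ethoxy-3,5-bis(methoxymethoxy)benzene | CCOc1cc(OCOC)cc(OCOC)c1
F4 | step 3 | 1-bromo-3-methylbut-2-ene | CC(C)=CCBr
F5 | step 3 | 5-ethoxy-1,3-bis(methoxymethoxy)-2-(3-methylbut-2-en-1-yl)benzene | CCOc1cc(OCOC)c(CC=C(C)C)c(OCOC)c1
F6 | step 3 | 5-ethoxy-2-(3-methylbut-2-en-1-yl)benzene-1,3-diol | CCOc1cc(O)c(CC=C(C)C)c(O)c1
F7 | step 2 | trimethyl(5-methylhex-4-en-1-yn-1-yl)silane | CC(C)=CCC#C[Si](C)(C)C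
F8 | step 2 | 5-methylhex-4-en-1-yne | CC(C)=CCC#C
F9 | step 5 | 6-ethoxy-2-hydroxy-3-(3-methylbut-2-en-1-yl)-4-(triisopropylsilyloxy)benzaldehyde | O=Cc1c(OCC)cc(O[Si](C(C)C)(C(C)C)C(C)C)c(CC=C(C)C)c1O
F10 | step 5 | 1-[6-ethoxy-2-hydroxy-3-(3-methylbut-2-en-1-yl)-4-(triisopropylsilyloxy)phenyl]ethan-1-ol, racemic | CC(O)c1c(OCC)cc(O[Si](C(C)C)(C(C)C)C(C)C)c(CC=C(C)C)c1O
F11 | step 9 | 3-[2,2-dimethyl-5-(triisopropylsilyloxy)-2H-chromen-8-yl]-5-ethoxy-8-(3-methylbut-2-en-1-yl)-7-(triisopropylsilyloxy)-4H-chromen-4-one | CCOc1cc(O[Si](C(C)C)(C(C)C)C(C)C)c(CC=C(C)C)c2occ(-c3ccc(O[Si](C(C)C)(C(C)C)C(C)C)c4c3OC(C)(C)C=C4)c(=O)c12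
A1 | alternative 1 | 5,7-bis(allyloxy)-3-[5-(allyloxy)-2,2-dimethyl-2H-chromen-8-yl]-8-(3-methylbut-2-en-1-yl)-4H-chromen-4-one | CC(C)=CCc1c(OCC=C)cc(OCC=C)c2c(=O)c(-c3ccc(OCC=C)c4c3OC(C)(C)C=C4)coc12
A2 | alternative 1 | trans-{3-[5-(allyloxy)-2,2-dimethyl-2H-chromen-8-yl]oxiran-2-yl}[4,6-bis(allyloxy)-2-(methoxymethoxy)-3-(3-methylbut-2-en-1-yl)phenyl]methanone, racemic | C=CCOc1cc(OCC=C)c(C(=O)[C@@H]4O[C@H]4c2ccc(OCC=C)c3c2OC(C)(C)C=C3)c(OCOC)c1CC=C(C)C
A3 | alternative 2 | 3-[2-hydroxy-3-(3-methylbut-2-en-1-yl)-4-(triisopropylsilyloxy)phenyl]-5,7-bis(methoxymethoxy)-8-(3-methylbut-2-en-1-yl)-4H-chromen-4-one | CC(C)=CCc1c(OCOC)cc(OCOC)c2c(=O)c(-c3ccc(O[Si](C(C)C)(C(C)C)C(C)C)c(CC=C(C)C)c3O)coc12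
A4 | alternative 2 | 3-[(1E)-4-diazo-3-oxobut-1-en-1-yl]-5,7-bis(methoxymethoxy)-8-(3-methylbut-2-en-1-yl)-4H-chromen-4-one | CC(C)=CCc1c(OCOC)cc(OCOC)c2c(=O)c(/C=C/C(=O)C=[N+]=[N-])coc12
A5 | alternative 3 | 3-[5-(tert-butyldimethylsilyloxy)-2,2-dimethyl-2H-chromen-8-yl]-5,7-dihydroxy-8-(3-methylbut-2-en-1-yl)-4H-chromen-4-one | CC(C)=CCc1c(O)cc(O)c2c(=O)c(-c3ccc(O[Si](C)(C)C(C)(C)C)c4c3OC(C)(C)C=C4)coc12
A6 | alternative 3 | 3-bromo-5-[5-(tert-butyldimethylsilyloxy)-2,2-dimethyl-2H-chromen-8-yl]-4H-pyran-4-one | O=c1c(Br)cocc1-c1ccc(O[Si](C)(C)C(C)(C)C)c2c1OC(C)(C)C=C2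
A7 | alternative 3 | 1-methoxy-7-methyl-1,3-bis(trimethylsilyloxy)octa-1,3,6-triene, double-bond geometry not fixed | COC(O[Si](C)(C)C)=CC(O[Si](C)(C)C)=CCC=C(C)C
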